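## Retrosynthetic overview

- 13,14-Dihydro-PGE1 ⇒ PGE2: both C=C bonds (cis-Δ5, trans-Δ13) are removed last by one hydrogenation, so the cheaper C20:4 acid can be used and no protecting group is needed.
- PGE2 ⇒ PGH2 ⇒ PGG2: the 9-keto-11-hydroxy unit is the isomerised 9,11-endoperoxide, and the 15-OH is the reduced 15-OOH.
- PGG2 ⇒ arachidonic acid + 2 O2: C11–O, O–C9, C8–C12 and C15–O are disconnected together in one cyclooxygenase-run radical cascade on the achiral, acyclic, unprotected acid. This single operation sets C8, C11, C12 and C15.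
- Ring order: 1,2-dioxolane first (11-peroxyl radical onto C9, 5-exo), cyclopentane second (C8 radical onto C12, 5-exo). The O–O bridge is then opened, leaving the cyclopentanone.

Assumption: ram seminal-vesicle microsomes (ovine COX-1 with its glutathione-dependent PGE synthase) are treated as a commercial catalyst, and because the route has only two steps the closing risk ranking covers both, with step 1 entered twice for its two independent stages.

## Route

Step 1
Reactants: 1 arachidonic acid ((5Z,8Z,11Z,14Z)-icosa-5,8,11,14-tetraenoic acid)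
Product: 4 prostaglandin E2 ((5Z,13E,15S)-11α,15-dihydroxy-9-oxoprosta-5,13-dienoic acid; 8R,11R,12R,15S), via prostaglandin G2 2 (not isolated), via prostaglandin H2 3 (not isolated)
Conditions: ram seminal-vesicle microsomes (COX-1 + PGE synthase), O2 (1 atm, sparged), glutathione (4 equiv), hydroquinone (0.1 equiv), 0.1 M Tris·HCl/1 mM EDTA pH 8.0, 37 °C, 45 min; then citric acid to pH 3.5, EtOAc extraction, SiO2 chromatography at 0–5 °C
Reagents that add atoms: dioxygen, O=O
Why: This is the prostaglandin H synthase reaction (enzyme-templated peroxyl-radical bis-cyclisation) followed by a Kornblum–DeLaMare-type endoperoxide isomerisation: the Tyr-385 radical removes the 13-pro-S hydrogen, O2 adds at C11 to give the 11R-peroxyl radical, this closes 5-exo onto C9 (dioxolane) and the C8 radical closes 5-exo onto C12 (cyclopentane) with the active site holding the two chains trans (8R, 12R), a second O2 enters at C15 on one face (15S), the peroxidase site reduces 15-OOH to 15-OH with glutathione as terminal reductant, and the glutathione-dependent E-isomerase removes the C9–H and opens the O–O bond so that C9 becomes the ketone while C11 keeps its oxygen and configuration (11R).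

Step 2
Reactants: 4 prostaglandin E2
Product: 5 13,14-dihydro-PGE1 (7-[(1R,2R,3R)-3-hydroxy-2-[(3S)-3-hydroxyoctyl]-5-oxocyclopentyl]heptanoic acid)
Conditions: H2 (1 atm), 5% Rh/Al2O3 (cat.), EtOAc, 0 °C → rt, 2 h; filter through Celite, crystallise from EtOAc/hexane
Reagents that add atoms: none
Why: Heterogeneous catalytic hydrogenation (syn addition of H2) saturates the cis-Δ5 and trans-Δ13 disubstituted alkenes without touching the ketone, the acid or the four existing stereocentres and creates no new stereocentre, and Rh/Al2O3 in neutral EtOAc is chosen because it causes little allylic C–O hydrogenolysis, alkene migration or β-ketol dehydration.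

## Compound list

1 | arachidonic acid; (5Z,8Z,11Z,14Z)-icosa-5,8,11,14-tetraenoic acid | CCCCC/C=C\C/C=C\C/C=C\C/C=C\CCCC(=O)O | starting material
2 | prostaglandin G2; (5Z,13E,15S)-9α,11α-epidioxy-15-hydroperoxyprosta-5,13-dienoic acid (8R,9S,11R,12R) | CCCCC[C@H](OO)/C=C/[C@H]1[C@H]2C[C@H](OO2)[C@@H]1C/C=C\CCCC(=O)O | intermediate
3 | prostaglandin H2; (5Z,13E,15S)-9α,11α-epidioxy-15-hydroxyprosta-5,13-dienoic acid (8R,9S,11R,12R) | CCCCC[C@H](O)/C=C/[C@H]1[C@H]2C[C@H](OO2)[C@@H]1C/C=C\CCCC(=O)O | intermediate
4 | prostaglandin E2; (5Z,13E,15S)-11α,15-dihydroxy-9-oxoprosta-5,13-dienoic acid (8R,11R,12R) | CCCCC[C@H](O)/C=C/[C@H]1[C@H](O)CC(=O)[C@@H]1C/C=C\CCCC(=O)O | intermediate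
5 | 13,14-dihydro-PGE1; 7-[(1R,2R,3R)-3-hydroxy-2-[(3S)-3-hydroxyoctyl]-5-oxocyclopentyl]heptanoic acid | CCCCC[C@H](O)CC[C@H]1[C@H](O)CC(=O)[C@@H]1CCCCCCC(=O)O | target

## Step count and risks

Total step count: 2
Longest linear sequence: 2

Steps most likely to fail (both steps of the route; step 1 appears twice, once for each of its stages):

1. **Step 1, fate of the endoperoxide** (E-ketol against D-ketol, F-diol and C17 fragmentation products; loss of 4 by dehydration on isolation). The fallback replaces the enzymatic isomerisation by a chemical adjustment of oxidation state. It sets out from 1 and comes back to the route at 4. The oxygenation is run without glutathione and quenched after a few minutes with SnCl2 in ethanol, so that endoperoxide 3 is reduced in the flask to prostaglandin F2α F1, a stable triol that is easy to purify. N-Trimethylsilyldiethylamine in acetone at −45 °C silylates the acid and the 11- and 15-hydroxyls but not the hindered 9-hydroxyl, giving prostaglandin F2α 11,15-bis(trimethylsilyl) ether trimethylsilyl ester F2. Collins reagent (CrO3·2 pyridine, CH2Cl2, 0 °C) oxidises the free 9-hydroxyl to prostaglandin E2 11,15-bis(trimethylsilyl) ether trimethylsilyl ester F3. MeOH/H2O/AcOH at rt removes the three silyl groups and gives 4.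

2. **Step 2, hydrogenation of the free ketol** (hydrogenolysis or isomerisation at the allylic C15 carbinol, or β-elimination of the 11-hydroxyl on the catalyst). The fallback changes to a protecting-group approach. It sets out from 4 and comes back to the route at 5. TBSCl and imidazole in DMF, followed by a short aqueous AcOH work-up that hydrolyses the silyl ester, give prostaglandin E2 11,15-bis(tert-butyldimethylsilyl) ether F4. H2 over 10% Pd/C in EtOAc reduces both alkenes to 13,14-dihydro-prostaglandin E1 11,15-bis(tert-butyldimethylsilyl) ether F5. HF·pyridine in MeCN at 0 °C then frees the two hydroxyls and gives 5.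

3. **Step 1, peroxidase half-reaction** (incomplete reduction of the 15-hydroperoxide and peroxidase-linked self-inactivation of the enzyme at preparative substrate loading). The fallback takes the hydroperoxide reduction out of the enzyme and does it chemically after the ketol is formed. It sets out from 1 and comes back to the route at 4. COX-1 apoenzyme reconstituted with Mn(III)-protoporphyrin IX (cyclooxygenase-competent, almost no peroxidase activity) is used, so that 2 accumulates. The glutathione-dependent E-isomerase converts 2 in the same flask into 15-hydroperoxy-prostaglandin E2 F6. After cold extraction, triphenylphosphine in Et2O at 0 °C reduces the hydroperoxide and gives 4.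

## Further compounds

F1 | step 1 | prostaglandin F2α; (5Z,13E,15S)-9α,11α,15-trihydroxyprosta-5,13-dienoic acid | CCCCC[C@H](O)/C=C/[C@H]1[C@H](O)C[C@H](O)[C@@H]1C/C=C\CCCC(=O)O
F2 | step 1 | prostaglandin F2α 11,15-bis(trimethylsilyl) ether trimethylsilyl ester | CCCCC[C@H](O[Si](C)(C)C)/C=C/[C@H]1[C@H](O[Si](C)(C)C)C[C@H](O)[C@@H]1C/C=C\CCCC(=O)O[Si](C)(C)C
F3 | step 1 | prostaglandin E2 11,15-bis(trimethylsilyl) ether trimethylsilyl ester | CCCCC[C@H](O[Si](C)(C)C)/C=C/[C@H]1[C@H](O[Si](C)(C)C)CC(=O)[C@@H]1C/C=C\CCCC(=O)O[Si](C)(C)C
F4 | step 2 | prostaglandin E2 11,15-bis(tert-butyldimethylsilyl) ether | CCCCC[C@H](O[Si](C)(C)C(C)(C)C)/C=C/[C@H]1[C@H](O[Si](C)(C)C(C)(C)C)CC(=O)[C@@H]1C/C=C\CCCC(=O)O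
F5 | step 2 | 13,14-dihydro-prostaglandin E1 11,15-bis(tert-butyldimethylsilyl) ether | CCCCC[C@H](O[Si](C)(C)C(C)(C)C)CC[C@H]1[C@H](O[Si](C)(C)C(C)(C)C)CC(=O)[C@@H]1CCCCCCC(=O)O
F6 | step 1 | 15-hydroperoxy-prostaglandin E2; (5Z,13E,15S)-15-hydroperoxy-11α-hydroxy-9-oxoprosta-5,13-dienoic acid | CCCCC[C@H](OO)/C=C/[C@H]1[C@H](O)CC(=O)[C@@H]1C/C=C\CCCC(=O)O
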